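The feature exploited is ring B of the flavanone half: a benzene ring carrying a carbon substituent at C1′, C8 of the flavone at C3′ and oxygen at C4′, which maps onto a 2-silyloxy-3-arylbutadiene plus a propiolate. Ring B is therefore not coupled to the flavone but grown on it: an 8-(3-silyloxybuta-1,3-dien-2-yl) derivative of tribenzyl apigenin undergoes Diels–Alder addition to methyl propiolate and DDQ aromatisation in one flask, forming C1′–C2′ and C5′–C6′ with the ester para to oxygen. The C8–C3′ bond originates from an aromatic Claisen rearrangement at the acetophenone stage. The ester carbon later becomes C2, set 2S by a thiourea-catalysed oxa-Michael cyclisation.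

Key step: step 8

The sense of induction by the bifunctional thiourea in step 14 is not assigned in advance. A control cyclisation on the analogue made from 4-(benzyloxy)benzaldehyde should show which pseudoenantiomer gives the 2S series.

Remark on names: Fl stands for the 5,7-bis(benzyloxy)-2-[4-(benzyloxy)phenyl]-4-oxo-4H-chromen-8-yl group.

Step 1
Reactants: 1 2,4,6-trihydroxyacetophenone
Product: 2 1-[2,4-bis(benzyloxy)-6-hydroxyphenyl]ethan-1-one
Conditions: BnBr (2.05 equiv), K2CO3, DMF, 0 °C to rt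
Reagents that add atoms: benzyl bromide, BrCc1ccccc1
Why: Williamson etherification in which the hydroxyl chelated to the acetyl carbonyl is the least nucleophilic, so the para and one ortho phenol should be benzylated and one ortho hydroxyl is left free.

Step 2
Reactants: 2 1-[2,4-bis(benzyloxy)-6-hydroxyphenyl]ethan-1-one; 3 allyl bromide
Product: 4 1-[2-(allyloxy)-4,6-bis(benzyloxy)phenyl]ethan-1-one
Conditions: 3 (1.5 equiv), K2CO3, DMF, 60 °C
Reagents that add atoms: none
Why: Williamson allylation of the remaining hydrogen-bonded phenol, which needs only a polar solvent and gentle heating, should give the aryl allyl ether.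

Step 3
Reactants: 4 1-[2-(allyloxy)-4,6-bis(benzyloxy)phenyl]ethan-1-one
Product: 5 1-[3-allyl-4,6-bis(benzyloxy)-2-hydroxyphenyl]ethan-1-one
Conditions: PhNEt2, 200 °C
Reagents that add atoms: none
Why: Aromatic Claisen rearrangement ([3,3]-sigmatropic shift) can only deliver the allyl group to C3, because the other ortho carbon carries the acetyl group, and tautomerisation restores the phenol next to the new C–C bond.

Step 4
Reactants: 5 1-[3-allyl-4,6-bis(benzyloxy)-2-hydroxyphenyl]ethan-1-one; 6 4-(benzyloxy)benzoyl chloride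
Product: 8 8-allyl-5,7-bis(benzyloxy)-2-[4-(benzyloxy)phenyl]-4H-chromen-4-one, via 1,3-diketone 7 (not isolated)
Conditions: LiN(SiMe3)2 (3.5 equiv), THF, −78 °C; 6, −78 °C to rt; aq. NH4Cl; crude, TsOH·H2O (cat.), PhMe, 80 °C
Reagents that add atoms: none
Why: Baker–Venkataraman-type C-aroylation of the lithium dianion gives the 1,3-diketone, whose acid-catalysed cyclodehydration onto the phenol flanked by the allyl group closes the chromen-4-one, so the allyl group must sit at C8.

Step 5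
Reactants: 8 8-allyl-5,7-bis(benzyloxy)-2-[4-(benzyloxy)phenyl]-4H-chromen-4-one
Product: 9 5,7-bis(benzyloxy)-2-[4-(benzyloxy)phenyl]-8-(2-oxopropyl)-4H-chromen-4-one
Conditions: PdCl2 (10 mol%), CuCl (1 equiv), O2 (1 atm), DMF/H2O 7:1, rt
Reagents that add atoms: water, O
Why: Tsuji–Wacker oxidation: Markovnikov hydroxypalladation of the terminal alkene and β-hydride elimination should give the methyl ketone, with CuCl and O2 returning zerovalent palladium to PdCl2, while benzyl ethers and the chromenone are inert.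

Step 6
Reactants: 9 5,7-bis(benzyloxy)-2-[4-(benzyloxy)phenyl]-8-(2-oxopropyl)-4H-chromen-4-one
Product: 10 5,7-bis(benzyloxy)-2-[4-(benzyloxy)phenyl]-8-(3-oxobut-1-en-2-yl)-4H-chromen-4-one
Conditions: (CH2O)n, diisopropylammonium trifluoroacetate (1 equiv), CF3CO2H (10 mol%), THF, reflux
Reagents that add atoms: formaldehyde (as paraformaldehyde), C=O
Why: Mannich-type α-methylenation: the ammonium salt forms the iminium ion of formaldehyde, which is attacked by the more substituted, aryl-activated enol, and loss of the amine from the β-amino ketone should give the 2-aryl enone.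

Step 7
Reactants: 10 5,7-bis(benzyloxy)-2-[4-(benzyloxy)phenyl]-8-(3-oxobut-1-en-2-yl)-4H-chromen-4-one
Product: 11 5,7-bis(benzyloxy)-2-[4-(benzyloxy)phenyl]-8-[3-(tert-butyldimethylsilyloxy)buta-1,3-dien-2-yl]-4H-chromen-4-one
Conditions: TBSOTf (1.3 equiv), Et3N (3 equiv), CH2Cl2, −78 to 0 °C; cold aq. NaHCO3
Reagents that add atoms: tert-butyldimethylsilyl trifluoromethanesulfonate, CC(C)(C)[Si](C)(C)OS(=O)(=O)C(F)(F)F
Why: Soft enolisation of the methyl ketone, its only enolisable position, with a silyl triflate and amine gives the cross-conjugated 2-silyloxydiene; the tert-butyldimethylsilyl group is chosen over trimethylsilyl so that the diene tolerates chromatography on amine-washed silica and prolonged heating, and reversible silylation of the chromenone oxygen is undone in the work-up.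

Step 8
Reactants: 11 5,7-bis(benzyloxy)-2-[4-(benzyloxy)phenyl]-8-[3-(tert-butyldimethylsilyloxy)buta-1,3-dien-2-yl]-4H-chromen-4-one; 12 methyl propiolate
Product: 15 methyl 3-Fl-4-hydroxybenzoate, via cyclohexa-1,4-diene adduct 13 (not isolated), via aryl silyl ether 14 (not isolated)
Conditions: 12 (5 equiv), BHT (cat.), PhMe, 110 °C, sealed tube; then DDQ (1.1 equiv), rt; then TBAF (3 equiv), THF, 0 °C; aq. NH4Cl
Reagents that add atoms: none
Why: The electron-rich 2-silyloxydiene 11 and the electron-poor alkyne 12 should combine in a concerted, asynchronous, normal-demand [4+2] cycloaddition in which the terminal CH2 next to the silyloxy carbon (future C5′) leads in bonding to the propiolate β-carbon (future C6′) while C2′–C1′ closes behind it. The closest known reaction type is the Diels–Alder reaction of 2-silyloxy-1,3-dienes with propiolates followed by quinone dehydrogenation to 4-oxygenated benzoates. Ring B is closed by this intermolecular cycloaddition as the cyclohexa-1,4-diene 13, from which DDQ takes hydride at the doubly allylic C2′ (cation stabilised by the silyloxy group) and a proton is lost from C5′ to give arene 14, whose silyl ether fluoride then cleaves. No stereocentre is formed. The step needs regioselectivity (ester para to the ring B oxygen, meta to the flavone), which the strongly donating silyloxy group secures because the flavonyl group on the neighbouring diene carbon is twisted out of conjugation by its two ortho substituents (the C7 benzyloxy group and ring oxygen O1) and cannot steer the addition. It also needs chemoselective dehydrogenation, secured by using DDQ at room temperature, where unsubstituted benzyl ethers and the chromenone are not attacked.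

Step 9
Reactants: 15 methyl 3-Fl-4-hydroxybenzoate
Product: 17 4-(benzyloxy)-3-Fl-benzoic acid, via benzyl ether ester 16 (not isolated)
Conditions: BnBr (1.3 equiv), K2CO3, DMF, 50 °C; then LiOH·H2O, H2O/MeOH, 50 °C; aq. HCl
Reagents that add atoms: benzyl bromide, BrCc1ccccc1; lithium hydroxide, [Li+].[OH-]
Why: Williamson benzylation of the hindered but acidic 4-hydroxybenzoate phenol followed in the same flask by saponification of the unhindered methyl ester should give the acid, the chromenone ring tolerating warm dilute hydroxide.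

Step 10
Reactants: 17 4-(benzyloxy)-3-Fl-benzoic acid
Product: 19 [4-(benzyloxy)-3-Fl-phenyl]methanol, via mixed carbonic anhydride 18 (not isolated)
Conditions: iBuOCOCl, N-methylmorpholine, THF, −15 °C; then NaBH4, H2O, 0 °C
Reagents that add atoms: none
Why: Reduction of a mixed carbonic anhydride with NaBH4 is fast at 0 °C, whereas the chromen-4-one carbonyl, a vinylogous ester, is not attacked by borohydride under these conditions; this is why aluminium hydride reduction of the ester itself, which would also reduce the chromenone, is avoided.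

Step 11
Reactants: 19 [4-(benzyloxy)-3-Fl-phenyl]methanol
Product: 20 4-(benzyloxy)-3-Fl-benzaldehyde
Conditions: MnO2 (10 equiv), CH2Cl2, rt
Reagents that add atoms: none
Why: MnO2 oxidises the benzylic alcohol to the aldehyde on the surface of the oxide and stops there, leaving ethers and chromenone untouched.

Step 12
Reactants: 2 1-[2,4-bis(benzyloxy)-6-hydroxyphenyl]ethan-1-one
Product: 21 tert-butyl 3-[2,4-bis(benzyloxy)-6-hydroxyphenyl]-3-oxopropanoate
Conditions: LiN(SiMe3)2 (3.2 equiv), THF, −78 °C; Boc2O (1.05 equiv), −78 to 0 °C; aq. NH4Cl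
Reagents that add atoms: di-tert-butyl dicarbonate, CC(C)(C)OC(=O)OC(=O)OC(C)(C)C
Why: Claisen-type C-acylation of the lithium dianion with the dicarbonate should give the β-keto ester, any aryl carbonate formed first being carried to the same product by base-induced O-to-C carboxyl transfer, and the tert-butyl ester does not lactonise onto the phenol.

Step 13
Reactants: 20 4-(benzyloxy)-3-Fl-benzaldehyde; 21 tert-butyl 3-[2,4-bis(benzyloxy)-6-hydroxyphenyl]-3-oxopropanoate
Product: 22 tert-butyl 2-[2,4-bis(benzyloxy)-6-hydroxybenzoyl]-3-[4-(benzyloxy)-3-Fl-phenyl]prop-2-enoate (alkene geometry not defined)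
Conditions: piperidine (10 mol%), AcOH (10 mol%), 4 Å MS, PhMe, rt
Reagents that add atoms: none
Why: Knoevenagel condensation under piperidinium acetate catalysis with removal of water should give the alkylidene β-keto ester, the bulky tert-butyl ester slowing uncatalysed ring closure enough for isolation.

Step 14
Reactants: 22 tert-butyl 2-[2,4-bis(benzyloxy)-6-hydroxybenzoyl]-3-[4-(benzyloxy)-3-Fl-phenyl]prop-2-enoate
Product: 25 (2S)-5,7-bis(benzyloxy)-2-[4-(benzyloxy)-3-Fl-phenyl]chroman-4-one, via tert-butyl ester 23 (not isolated), via keto acid 24 (not isolated)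
Conditions: 9-amino(9-deoxy)epi-quinine or 9-amino(9-deoxy)epi-quinidine 3,5-bis(trifluoromethyl)phenyl thiourea (10 mol%, using the pseudoenantiomer that gives 2S), PhMe, −25 °C; then TsOH·H2O (1 equiv), 80 °C
Reagents that add atoms: none
Why: Bifunctional cinchona-thiourea catalysis of an intramolecular oxa-Michael addition (6-endo-trig), in which the thiourea binds the β-keto ester and the quinuclidine activates the phenol so that oxygen adds to one face of the alkylidene and fixes C2 as S, after which TsOH cleaves the tert-butyl ester and the β-keto acid loses CO2 without touching C2.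

Step 15
Reactants: 25 (2S)-5,7-bis(benzyloxy)-2-[4-(benzyloxy)-3-Fl-phenyl]chroman-4-one
Product: 26 (2S)-5,7-dihydroxy-2-{4-hydroxy-3-[5,7-dihydroxy-2-(4-hydroxyphenyl)-4-oxo-4H-chromen-8-yl]phenyl}chroman-4-one (target)
Conditions: H2 (1 atm), 10% Pd/C, THF/MeOH 1:1, rt
Reagents that add atoms: none
Why: Hydrogenolysis of the six benzyl ethers over palladium under neutral conditions should free all phenols without reducing either carbonyl group or the chromenone C2=C3 bond and without opening or epimerising the flavanone at C2.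

Compound list

1 | 2,4,6-trihydroxyacetophenone | CC(=O)c1c(O)cc(O)cc1O | starting material
2 | 1-[2,4-bis(benzyloxy)-6-hydroxyphenyl]ethan-1-one | CC(=O)c1c(O)cc(OCc2ccccc2)cc1OCc1ccccc1 | intermediate
3 | allyl bromide | C=CCBr | starting material
4 | 1-[2-(allyloxy)-4,6-bis(benzyloxy)phenyl]ethan-1-one | CC(=O)c1c(OCC=C)cc(OCc2ccccc2)cc1OCc1ccccc1 | intermediate
5 | 1-[3-allyl-4,6-bis(benzyloxy)-2-hydroxyphenyl]ethan-1-one | CC(=O)c1c(O)c(CC=C)c(OCc2ccccc2)cc1OCc1ccccc1 | intermediate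
6 | 4-(benzyloxy)benzoyl chloride | O=C(Cl)c1ccc(OCc2ccccc2)cc1 | starting material
7 | 1-[3-allyl-4,6-bis(benzyloxy)-2-hydroxyphenyl]-3-[4-(benzyloxy)phenyl]propane-1,3-dione | O=C(CC(=O)c1ccc(OCc2ccccc2)cc1)c1c(O)c(CC=C)c(OCc2ccccc2)cc1OCc1ccccc1 | intermediate
8 | 8-allyl-5,7-bis(benzyloxy)-2-[4-(benzyloxy)phenyl]-4H-chromen-4-one | C=CCc1c(OCc2ccccc2)cc(OCc2ccccc2)c2c(=O)cc(-c3ccc(OCc4ccccc4)cc3)oc12 | intermediate
9 | 5,7-bis(benzyloxy)-2-[4-(benzyloxy)phenyl]-8-(2-oxopropyl)-4H-chromen-4-one | CC(=O)Cc1c(OCc2ccccc2)cc(OCc2ccccc2)c2c(=O)cc(-c3ccc(OCc4ccccc4)cc3)oc12 | intermediate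
10 | 5,7-bis(benzyloxy)-2-[4-(benzyloxy)phenyl]-8-(3-oxobut-1-en-2-yl)-4H-chromen-4-one | CC(=O)C(=C)c1c(OCc2ccccc2)cc(OCc2ccccc2)c2c(=O)cc(-c3ccc(OCc4ccccc4)cc3)oc12 | intermediate
11 | 5,7-bis(benzyloxy)-2-[4-(benzyloxy)phenyl]-8-[3-(tert-butyldimethylsilyloxy)buta-1,3-dien-2-yl]-4H-chromen-4-one | C=C(O[Si](C)(C)C(C)(C)C)C(=C)c1c(OCc2ccccc2)cc(OCc2ccccc2)c2c(=O)cc(-c3ccc(OCc4ccccc4)cc3)oc12 | intermediate
12 | methyl propiolate | C#CC(=O)OC | starting material
13 | methyl 5-{5,7-bis(benzyloxy)-2-[4-(benzyloxy)phenyl]-4-oxo-4H-chromen-8-yl}-4-(tert-butyldimethylsilyloxy)cyclohexa-1,4-diene-1-carboxylate | COC(=O)C1=CCC(O[Si](C)(C)C(C)(C)C)=C(C1)c1c(OCc2ccccc2)cc(OCc2ccccc2)c2c(=O)cc(-c3ccc(OCc4ccccc4)cc3)oc12 | intermediate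
14 | methyl 3-{5,7-bis(benzyloxy)-2-[4-(benzyloxy)phenyl]-4-oxo-4H-chromen-8-yl}-4-(tert-butyldimethylsilyloxy)benzoate | COC(=O)c1ccc(O[Si](C)(C)C(C)(C)C)c(-c2c(OCc3ccccc3)cc(OCc3ccccc3)c3c(=O)cc(-c4ccc(OCc5ccccc5)cc4)oc23)c1 | intermediate
15 | methyl 3-{5,7-bis(benzyloxy)-2-[4-(benzyloxy)phenyl]-4-oxo-4H-chromen-8-yl}-4-hydroxybenzoate | COC(=O)c1ccc(O)c(-c2c(OCc3ccccc3)cc(OCc3ccccc3)c3c(=O)cc(-c4ccc(OCc5ccccc5)cc4)oc23)c1 | intermediate
16 | methyl 4-(benzyloxy)-3-{5,7-bis(benzyloxy)-2-[4-(benzyloxy)phenyl]-4-oxo-4H-chromen-8-yl}benzoate | COC(=O)c1ccc(OCc2ccccc2)c(-c2c(OCc3ccccc3)cc(OCc3ccccc3)c3c(=O)cc(-c4ccc(OCc5ccccc5)cc4)oc23)c1 | intermediate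
17 | 4-(benzyloxy)-3-{5,7-bis(benzyloxy)-2-[4-(benzyloxy)phenyl]-4-oxo-4H-chromen-8-yl}benzoic acid | OC(=O)c1ccc(OCc2ccccc2)c(-c2c(OCc3ccccc3)cc(OCc3ccccc3)c3c(=O)cc(-c4ccc(OCc5ccccc5)cc4)oc23)c1 | intermediate
18 | 4-(benzyloxy)-3-{5,7-bis(benzyloxy)-2-[4-(benzyloxy)phenyl]-4-oxo-4H-chromen-8-yl}benzoic isobutyl carbonic anhydride | CC(C)COC(=O)OC(=O)c1ccc(OCc2ccccc2)c(-c2c(OCc3ccccc3)cc(OCc3ccccc3)c3c(=O)cc(-c4ccc(OCc5ccccc5)cc4)oc23)c1 | intermediate
19 | 5,7-bis(benzyloxy)-8-[2-(benzyloxy)-5-(hydroxymethyl)phenyl]-2-[4-(benzyloxy)phenyl]-4H-chromen-4-one | OCc1ccc(OCc2ccccc2)c(-c2c(OCc3ccccc3)cc(OCc3ccccc3)c3c(=O)cc(-c4ccc(OCc5ccccc5)cc4)oc23)c1 | intermediate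
20 | 4-(benzyloxy)-3-{5,7-bis(benzyloxy)-2-[4-(benzyloxy)phenyl]-4-oxo-4H-chromen-8-yl}benzaldehyde | O=Cc1ccc(OCc2ccccc2)c(-c2c(OCc3ccccc3)cc(OCc3ccccc3)c3c(=O)cc(-c4ccc(OCc5ccccc5)cc4)oc23)c1 | intermediate
21 | tert-butyl 3-[2,4-bis(benzyloxy)-6-hydroxyphenyl]-3-oxopropanoate | CC(C)(C)OC(=O)CC(=O)c1c(O)cc(OCc2ccccc2)cc1OCc1ccccc1 | intermediate
22 | tert-butyl 2-[2,4-bis(benzyloxy)-6-hydroxybenzoyl]-3-(4-(benzyloxy)-3-{5,7-bis(benzyloxy)-2-[4-(benzyloxy)phenyl]-4-oxo-4H-chromen-8-yl}phenyl)prop-2-enoate, alkene geometry not defined | CC(C)(C)OC(=O)C(=Cc1ccc(OCc2ccccc2)c(-c2c(OCc3ccccc3)cc(OCc3ccccc3)c3c(=O)cc(-c4ccc(OCc5ccccc5)cc4)oc23)c1)C(=O)c1c(O)cc(OCc2ccccc2)cc1OCc1ccccc1 | intermediate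
23 | tert-butyl (2S)-5,7-bis(benzyloxy)-2-(4-(benzyloxy)-3-{5,7-bis(benzyloxy)-2-[4-(benzyloxy)phenyl]-4-oxo-4H-chromen-8-yl}phenyl)-4-oxochromane-3-carboxylate, C3 epimerisable and not defined | CC(C)(C)OC(=O)C1C(=O)c2c(OCc3ccccc3)cc(OCc3ccccc3)cc2O[C@@H]1c1ccc(OCc2ccccc2)c(-c2c(OCc3ccccc3)cc(OCc3ccccc3)c3c(=O)cc(-c4ccc(OCc5ccccc5)cc4)oc23)c1 | intermediate
24 | (2S)-5,7-bis(benzyloxy)-2-(4-(benzyloxy)-3-{5,7-bis(benzyloxy)-2-[4-(benzyloxy)phenyl]-4-oxo-4H-chromen-8-yl}phenyl)-4-oxochromane-3-carboxylic acid, C3 not defined | OC(=O)C1C(=O)c2c(OCc3ccccc3)cc(OCc3ccccc3)cc2O[C@@H]1c1ccc(OCc2ccccc2)c(-c2c(OCc3ccccc3)cc(OCc3ccccc3)c3c(=O)cc(-c4ccc(OCc5ccccc5)cc4)oc23)c1 | intermediate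
25 | (2S)-5,7-bis(benzyloxy)-2-(4-(benzyloxy)-3-{5,7-bis(benzyloxy)-2-[4-(benzyloxy)phenyl]-4-oxo-4H-chromen-8-yl}phenyl)chroman-4-one | O=C1C[C@@H](c2ccc(OCc3ccccc3)c(-c3c(OCc4ccccc4)cc(OCc4ccccc4)c4c(=O)cc(-c5ccc(OCc6ccccc6)cc5)oc34)c2)Oc2cc(OCc3ccccc3)cc(OCc3ccccc3)c21 | intermediate
26 | (2S)-5,7-dihydroxy-2-{4-hydroxy-3-[5,7-dihydroxy-2-(4-hydroxyphenyl)-4-oxo-4H-chromen-8-yl]phenyl}chroman-4-one | O=C1C[C@@H](c2ccc(O)c(-c3c(O)cc(O)c4c(=O)cc(-c5ccc(O)cc5)oc34)c2)Oc2cc(O)cc(O)c21 | target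

Total step count: 15. Longest linear sequence: 14 steps (steps 1 to 11, then 13 to 15); step 12 is a one-step branch from 2.

Steps most likely to fail

Step 8. The diene carries the twisted flavonyl group and the silyl ether on adjacent carbons and may populate the reactive s-cis geometry poorly, so that hydrolysis back to the enone or oligomerisation could outrun cycloaddition; addition in the wrong orientation is a lesser risk. The fallback gives up the ring construction and makes the C8–C3′ bond by Suzuki–Miyaura coupling. It sets out from 2 and 6 and comes back at 20. Aroylation of the dianion of 2 with 6 under the conditions of step 4 gives 1-[2,4-bis(benzyloxy)-6-hydroxyphenyl]-3-[4-(benzyloxy)phenyl]propane-1,3-dione F1, which TsOH cyclises to 5,7-bis(benzyloxy)-2-[4-(benzyloxy)phenyl]-4H-chromen-4-one F2. Electrophilic iodination (N-iodosuccinimide, CF3CO2H cat., MeCN), which in 5,7-dialkoxy chromenones takes place at C8, should give 5,7-bis(benzyloxy)-2-[4-(benzyloxy)phenyl]-8-iodo-4H-chromen-4-one F3. Coupling of F3 with commercial [2-(benzyloxy)-5-formylphenyl]boronic acid (O=Cc1ccc(OCc2ccccc2)c(B(O)O)c1; Pd(OAc)2, SPhos, K3PO4, PhMe/H2O, 90 °C) should give aldehyde 20 directly.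

Step 14. The electron-rich, doubly ortho-substituted hydroxyaryl ketone may close the ring without the catalyst, and the benzylic C2–O bond may open and re-close under TsOH at 80 °C; either process would lower the enantiomeric purity. The fallback replaces catalysis by resolution. It sets out from 20 and 2 and comes back at 25. Claisen–Schmidt condensation (KOH, EtOH/THF, rt) should give the (E)-2′-hydroxychalcone F4, and NaOAc in refluxing EtOH should cyclise it to the racemic hexabenzyl flavanone F5. Preparative chromatography on a chiral stationary phase (amylose tris(3,5-dimethylphenylcarbamate)) then separates 25 from the (2R)-antipode F6, which NaOAc re-equilibrates to F5 for another pass.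

Step 6. Aminomethylation may take place on the methyl side of the ketone or twice, and the 2-aryl enone may oligomerise under hot acidic conditions. The fallback builds the enone from an aldehyde that has only one enolisable position. It sets out from 8 and comes back at 10. Lemieux–Johnson cleavage of the allyl group (OsO4 cat., NaIO4, 2,6-lutidine, dioxane/H2O) should give the arylacetaldehyde F7. Amine-catalysed α-methylenation (aq. HCHO, pyrrolidine, EtCO2H, iPrOH, 45 °C) should give the 2-arylacrolein F8. Aldehyde-selective methyl addition with MeTi(OiPr)3 (THF, −40 °C), which leaves the chromenone alone, should give the racemic allylic alcohol F9, and MnO2 in CH2Cl2 should oxidise it to enone 10.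

Further compounds

F1 | step 8 | 1-[2,4-bis(benzyloxy)-6-hydroxyphenyl]-3-[4-(benzyloxy)phenyl]propane-1,3-dione | O=C(CC(=O)c1ccc(OCc2ccccc2)cc1)c1c(O)cc(OCc2ccccc2)cc1OCc1ccccc1
F2 | step 8 | 5,7-bis(benzyloxy)-2-[4-(benzyloxy)phenyl]-4H-chromen-4-one | O=c1cc(-c2ccc(OCc3ccccc3)cc2)oc2cc(OCc3ccccc3)cc(OCc3ccccc3)c12
F3 | step 8 | 5,7-bis(benzyloxy)-2-[4-(benzyloxy)phenyl]-8-iodo-4H-chromen-4-one | Ic1c(OCc2ccccc2)cc(OCc2ccccc2)c2c(=O)cc(-c3ccc(OCc4ccccc4)cc3)oc12
F4 | step 14 | (E)-1-[2,4-bis(benzyloxy)-6-hydroxyphenyl]-3-(4-(benzyloxy)-3-{5,7-bis(benzyloxy)-2-[4-(benzyloxy)phenyl]-4-oxo-4H-chromen-8-yl}phenyl)prop-2-en-1-one | O=C(/C=C/c1ccc(OCc2ccccc2)c(-c2c(OCc3ccccc3)cc(OCc3ccccc3)c3c(=O)cc(-c4ccc(OCc5ccccc5)cc4)oc23)c1)c1c(O)cc(OCc2ccccc2)cc1OCc1ccccc1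
F5 | step 14 | racemic 5,7-bis(benzyloxy)-2-(4-(benzyloxy)-3-{5,7-bis(benzyloxy)-2-[4-(benzyloxy)phenyl]-4-oxo-4H-chromen-8-yl}phenyl)chroman-4-one | O=C1CC(c2ccc(OCc3ccccc3)c(-c3c(OCc4ccccc4)cc(OCc4ccccc4)c4c(=O)cc(-c5ccc(OCc6ccccc6)cc5)oc34)c2)Oc2cc(OCc3ccccc3)cc(OCc3ccccc3)c21
F6 | step 14 | (2R)-5,7-bis(benzyloxy)-2-(4-(benzyloxy)-3-{5,7-bis(benzyloxy)-2-[4-(benzyloxy)phenyl]-4-oxo-4H-chromen-8-yl}phenyl)chroman-4-one | O=C1C[C@H](c2ccc(OCc3ccccc3)c(-c3c(OCc4ccccc4)cc(OCc4ccccc4)c4c(=O)cc(-c5ccc(OCc6ccccc6)cc5)oc34)c2)Oc2cc(OCc3ccccc3)cc(OCc3ccccc3)c21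
F7 | step 6 | 2-{5,7-bis(benzyloxy)-2-[4-(benzyloxy)phenyl]-4-oxo-4H-chromen-8-yl}acetaldehyde | O=CCc1c(OCc2ccccc2)cc(OCc2ccccc2)c2c(=O)cc(-c3ccc(OCc4ccccc4)cc3)oc12
F8 | step 6 | 2-{5,7-bis(benzyloxy)-2-[4-(benzyloxy)phenyl]-4-oxo-4H-chromen-8-yl}prop-2-enal | C=C(C=O)c1c(OCc2ccccc2)cc(OCc2ccccc2)c2c(=O)cc(-c3ccc(OCc4ccccc4)cc3)oc12
F9 | step 6 | racemic 5,7-bis(benzyloxy)-2-[4-(benzyloxy)phenyl]-8-(3-hydroxybut-1-en-2-yl)-4H-chromen-4-one | CC(O)C(=C)c1c(OCc2ccccc2)cc(OCc2ccccc2)c2c(=O)cc(-c3ccc(OCc4ccccc4)cc3)oc12
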